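**Strategy**

Everything rests on closing the oxolane ring by the C2–C3 bond, C2 being the benzylic ring carbon next to O1 and C3 the carbon that carries the CH2O ester arm. The key step exploits that C2 is an acetal-level, aryl-stabilised oxocarbenium carbon and that C3 turns into an enolate carbon once its CH2O carbon is a lactone carbonyl tied to the benzylic carbon of the C4 benzyl group. From a trans-4-(alkoxymethyl)-5-aryl-γ-butyrolactone bearing a mixed veratraldehyde acetal on O1, a Mukaiyama-type cyclisation forms C2–C3, sets C2 and C3, and the temporary lactone ring forces the 3,4-cis arrangement; it is later opened by hydrogenolysis.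

Key step: step 5

Remark: acetal 8 is taken as a purchasable reagent; the acetal carbon of 9 forms as both epimers, which is immaterial because it becomes planar in step 5.

**Route**

Step 1
Reactants: 1 (4S)-4-benzyl-1,3-oxazolidin-2-one; 2 methyl 4-chloro-4-oxobutanoate
Product: 3 methyl 4-[(4S)-4-benzyl-2-oxo-1,3-oxazolidin-3-yl]-4-oxobutanoate
Conditions: n-BuLi, THF, −78 °C; then 2, −78 to 0 °C
Reagents that add atoms: none
Why: N-acylation of the lithiated oxazolidinone by the acid chloride is much faster than attack at the methyl ester, so the imide should form selectively.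

Step 2
Reactants: 3 methyl 4-[(4S)-4-benzyl-2-oxo-1,3-oxazolidin-3-yl]-4-oxobutanoate; 4 3,4-dimethoxybenzaldehyde
Product: 6 (4S)-4-benzyl-3-{[(2S,3S)-2-(3,4-dimethoxyphenyl)-5-oxooxolan-3-yl]carbonyl}-1,3-oxazolidin-2-one, via syn-aldol adduct 5 (not isolated)
Conditions: Bu2BOTf, iPr2NEt, CH2Cl2, 0 °C; then 4, −78 to 0 °C; H2O2, MeOH, pH 7 buffer; then TsOH (cat.), CH2Cl2, rt
Reagents that add atoms: none
Why: Evans syn-aldol reaction, in which the Z-boron enolate formed at the imide α-CH2 (not at the ester) adds to the aldehyde through a Zimmerman–Traxler chair on the face left open by the (S)-benzyl group, setting the future C4 and the sacrificial benzylic carbinol center as the (S,S) syn pair, after which the γ-hydroxy ester should lactonise to the trans lactone.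

Step 3
Reactants: 6 (4S)-4-benzyl-3-{[(2S,3S)-2-(3,4-dimethoxyphenyl)-5-oxooxolan-3-yl]carbonyl}-1,3-oxazolidin-2-one
Product: 7 (4R,5S)-5-(3,4-dimethoxyphenyl)-4-(hydroxymethyl)oxolan-2-one
Conditions: NaBH4, THF/H2O (4:1), 0 °C; NH4Cl quench
Reagents that add atoms: none
Why: Reductive removal of the auxiliary, which should be chemoselective because the exocyclic imide carbonyl is far more electrophilic than the γ-lactone, and which touches no stereocenter.

Step 4
Reactants: 7 (4R,5S)-5-(3,4-dimethoxyphenyl)-4-(hydroxymethyl)oxolan-2-one; 8 3,4-dimethoxybenzaldehyde dimethyl acetal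
Product: 9 (4R,5S)-5-(3,4-dimethoxyphenyl)-4-{[(3,4-dimethoxyphenyl)(methoxy)methoxy]methyl}oxolan-2-one (both epimers at the acetal carbon)
Conditions: 8 (5 equiv), PPTS (cat.), PhMe, 40 °C, reduced pressure (removal of MeOH); Et3N quench
Reagents that add atoms: none
Why: Acid-catalysed transacetalisation, driven by excess 8 and removal of methanol, should put the future C2 onto O1 before any C–C bond is made.

Step 5
Reactants: 9 (4R,5S)-5-(3,4-dimethoxyphenyl)-4-{[(3,4-dimethoxyphenyl)(methoxy)methoxy]methyl}oxolan-2-one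
Product: 12 (3S,3aR,6S,6aS)-3,6-bis(3,4-dimethoxyphenyl)tetrahydro-1H,3H-furo[3,4-c]furan-1-one, via silyl ketene acetal 10 (not isolated), via oxocarbenium triflate 11 (not isolated)
Conditions: LiN(iPr)2, Me3SiCl, THF, −78 °C; pentane filtration; then Me3SiOTf (0.2 equiv), CH2Cl2 (0.01 M), −78 to −40 °C
Reagents that add atoms: none
Why: LiN(iPr)2/Me3SiCl converts the lactone into its cyclic silyl ketene acetal 10, catalytic Me3SiOTf then removes the methoxy group of the mixed acetal to give the aryl-stabilised oxocarbenium ion 11, and the ketene acetal carbon C3 adds to its carbon C2, after which loss of the silyl group from the lactone carbonyl returns the catalyst. The closest known reaction types are the Mukaiyama addition of silyl ketene acetals to acetals and the Lewis-acid ring contraction of 4,5-dihydro-1,3-dioxepines to 2-substituted oxolane-3-carbaldehydes, in which an enolate and an oxocarbenium ion joined by the same O–CH2–CH chain close this very bond. The oxolane ring closes in the 5-(enolexo) mode with respect to the ketene acetal and endo with respect to the C=O+ unit, giving a cis-fused 3,7-dioxabicyclo[3.3.0]octanone. C3 is controlled by the C4 stereocenter through the lactone template, because only cis fusion of the two five-membered rings is possible, so the C3 carbonyl carbon and the C4 benzylic carbon end up cis; C2 is controlled by the bicycle, the aryl group taking the exo (convex) position trans to the C3 carbonyl carbon, and an endo isomer should equilibrate to exo under the acid by reversible ionisation of the electron-rich benzylic C2–O1 bond. The step needs ionisation with loss of methoxide and intramolecular capture at carbon, which high dilution, low temperature and the reversibility of the unproductive ionisation (ion-pair return) should secure, while the sacrificial aryl-bearing lactone center sits exo and should not interfere.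

Step 6
Reactants: 12 (3S,3aR,6S,6aS)-3,6-bis(3,4-dimethoxyphenyl)tetrahydro-1H,3H-furo[3,4-c]furan-1-one
Product: 13 (2S,3S,4R)-4-(3,4-dimethoxybenzyl)-2-(3,4-dimethoxyphenyl)oxolane-3-carboxylic acid
Conditions: H2 (1 atm), 10% Pd/C, EtOAc/AcOH (10:1), rt, stopped after 1 equiv H2
Reagents that add atoms: none
Why: Hydrogenolysis should cleave the benzylic lactone C–O bond faster than the benzylic ether C2–O1 bond because carboxylate is the better leaving group, which opens the temporary ring, turns the sacrificial center into the CH2 of the benzyl group and leaves C2, C3 and C4 untouched.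

Step 7
Reactants: 13 (2S,3S,4R)-4-(3,4-dimethoxybenzyl)-2-(3,4-dimethoxyphenyl)oxolane-3-carboxylic acid
Product: 14 [(2S,3R,4R)-4-(3,4-dimethoxybenzyl)-2-(3,4-dimethoxyphenyl)oxolan-3-yl]methanol
Conditions: LiAlH4, THF, 0 °C to rt
Reagents that add atoms: none
Why: Hydride reduction of the carboxylic acid to the primary alcohol should proceed through the non-enolisable carboxylate, so C3 is not epimerised.

Step 8
Reactants: 14 [(2S,3R,4R)-4-(3,4-dimethoxybenzyl)-2-(3,4-dimethoxyphenyl)oxolan-3-yl]methanol; 15 (Z)-2-methylbut-2-enoic acid (angelic acid)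
Product: 16 leoligin, [(2S,3R,4R)-4-(3,4-dimethoxybenzyl)-2-(3,4-dimethoxyphenyl)oxolan-3-yl]methyl (2Z)-2-methylbut-2-enoate
Conditions: PPh3, DIAD, THF, 0 °C to rt
Reagents that add atoms: none
Why: Mitsunobu esterification activates the primary alcohol and not the acid, so the (Z)-alkene should not be exposed to the acyl activation that isomerises angelates to tiglates, and no stereocenter is involved.

**Compound list**

1 | (4S)-4-benzyl-1,3-oxazolidin-2-one | O=C1OC[C@H](Cc2ccccc2)N1 | starting material
2 | methyl 4-chloro-4-oxobutanoate | COC(=O)CCC(Cl)=O | starting material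
3 | methyl 4-[(4S)-4-benzyl-2-oxo-1,3-oxazolidin-3-yl]-4-oxobutanoate | COC(=O)CCC(=O)N1[C@@H](Cc2ccccc2)COC1=O | intermediate
4 | 3,4-dimethoxybenzaldehyde (veratraldehyde) | COc1ccc(C=O)cc1OC | starting material
5 | methyl (3S)-4-[(4S)-4-benzyl-2-oxo-1,3-oxazolidin-3-yl]-3-[(S)-(3,4-dimethoxyphenyl)(hydroxy)methyl]-4-oxobutanoate (syn-aldol adduct, not isolated) | COC(=O)C[C@H](C(=O)N1[C@@H](Cc2ccccc2)COC1=O)[C@H](O)c1ccc(OC)c(OC)c1 | intermediate
6 | (4S)-4-benzyl-3-{[(2S,3S)-2-(3,4-dimethoxyphenyl)-5-oxooxolan-3-yl]carbonyl}-1,3-oxazolidin-2-one (trans lactone) | O=C1C[C@H](C(=O)N2[C@@H](Cc3ccccc3)COC2=O)[C@@H](c2ccc(OC)c(OC)c2)O1 | intermediate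
7 | (4R,5S)-5-(3,4-dimethoxyphenyl)-4-(hydroxymethyl)oxolan-2-one | O=C1C[C@H](CO)[C@@H](c2ccc(OC)c(OC)c2)O1 | intermediate
8 | 3,4-dimethoxybenzaldehyde dimethyl acetal | COC(OC)c1ccc(OC)c(OC)c1 | starting material
9 | (4R,5S)-5-(3,4-dimethoxyphenyl)-4-{[(3,4-dimethoxyphenyl)(methoxy)methoxy]methyl}oxolan-2-one (both acetal epimers) | O=C1C[C@H](COC(OC)c2ccc(OC)c(OC)c2)[C@@H](c2ccc(OC)c(OC)c2)O1 | intermediate
10 | {[(4R,5S)-5-(3,4-dimethoxyphenyl)-4-{[(3,4-dimethoxyphenyl)(methoxy)methoxy]methyl}-4,5-dihydrofuran-2-yl]oxy}trimethylsilane (silyl ketene acetal, not isolated) | C[Si](C)(C)OC1=C[C@H](COC(OC)c2ccc(OC)c(OC)c2)[C@@H](c2ccc(OC)c(OC)c2)O1 | intermediate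
11 | (3,4-dimethoxybenzylidene){[(2S,3R)-2-(3,4-dimethoxyphenyl)-5-(trimethylsilyloxy)-2,3-dihydrofuran-3-yl]methyl}oxonium triflate (not isolated) | C[Si](C)(C)OC1=C[C@H](C[O+]=Cc2ccc(OC)c(OC)c2)[C@@H](c2ccc(OC)c(OC)c2)O1.[O-]S(=O)(=O)C(F)(F)F | intermediate
12 | (3S,3aR,6S,6aS)-3,6-bis(3,4-dimethoxyphenyl)tetrahydro-1H,3H-furo[3,4-c]furan-1-one (cis-fused, both aryl groups exo) | O=C1O[C@H](c2ccc(OC)c(OC)c2)[C@H]2CO[C@H](c3ccc(OC)c(OC)c3)[C@@H]12 | intermediate
13 | (2S,3S,4R)-4-(3,4-dimethoxybenzyl)-2-(3,4-dimethoxyphenyl)oxolane-3-carboxylic acid | OC(=O)[C@H]1[C@@H](Cc2ccc(OC)c(OC)c2)CO[C@@H]1c1ccc(OC)c(OC)c1 | intermediate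
14 | [(2S,3R,4R)-4-(3,4-dimethoxybenzyl)-2-(3,4-dimethoxyphenyl)oxolan-3-yl]methanol | OC[C@H]1[C@@H](Cc2ccc(OC)c(OC)c2)CO[C@@H]1c1ccc(OC)c(OC)c1 | intermediate
15 | (Z)-2-methylbut-2-enoic acid (angelic acid) | C/C=C(/C)C(=O)O | starting material
16 | leoligin | C/C=C(/C)C(=O)OC[C@H]1[C@@H](Cc2ccc(OC)c(OC)c2)CO[C@@H]1c1ccc(OC)c(OC)c1 | target

**Count and risks**

Total step count: 8. Longest linear sequence: 8 steps (1 to 16).

Steps most likely to fail:

Step 5. The mixed acetal may ionise on the tethered oxygen, so that the oxocarbenium ion leaves the molecule and is captured intermolecularly, or the silyl ketene acetal may be protonated before it cyclises.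

Step 6. Hydrogenolysis may not stop at the lactone and may also cleave the benzylic C2–O1 ether bond. The fallback removes the benzylic oxygen by a radical path and sets out from 12. LiAlH4 (THF, 0 °C) should give the diol F1, and t-BuMe2SiCl/imidazole (DMF, 0 °C) should silylate only the primary hydroxyl to give the silyl ether F2. NaH, CS2, then MeI (THF) should give the S-methyl xanthate F3. Barton–McCombie deoxygenation (Bu3SnH, AIBN, PhMe, 90 °C) should give the benzyl compound F4, and Bu4NF (THF) then returns the route to 14.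

Step 3. The basic borohydride medium may cause β-elimination of the lactone carboxylate from the imide, or migration of the lactone onto the new primary hydroxyl. The fallback avoids alkoxide-forming reduction of the imide and sets out from 6. LiOH/H2O2 (THF/H2O, 0 °C) should hydrolyse the imide to the paraconic acid F5, and BH3·SMe2 (THF, 0 °C) should reduce the carboxylic acid in the presence of the lactone, rejoining the route at 7.

**Further compounds**

F1 | step 6 | (S)-(3,4-dimethoxyphenyl)[(3R,4R,5S)-5-(3,4-dimethoxyphenyl)-4-(hydroxymethyl)oxolan-3-yl]methanol | OC[C@H]1[C@@H]([C@H](O)c2ccc(OC)c(OC)c2)CO[C@@H]1c1ccc(OC)c(OC)c1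
F2 | step 6 | (S)-[(3R,4R,5S)-4-{[(tert-butyldimethylsilyl)oxy]methyl}-5-(3,4-dimethoxyphenyl)oxolan-3-yl](3,4-dimethoxyphenyl)methanol | CC(C)(C)[Si](C)(C)OC[C@H]1[C@@H]([C@H](O)c2ccc(OC)c(OC)c2)CO[C@@H]1c1ccc(OC)c(OC)c1
F3 | step 6 | O-{(S)-[(3R,4R,5S)-4-{[(tert-butyldimethylsilyl)oxy]methyl}-5-(3,4-dimethoxyphenyl)oxolan-3-yl](3,4-dimethoxyphenyl)methyl} S-methyl carbonodithioate | CC(C)(C)[Si](C)(C)OC[C@H]1[C@@H]([C@H](OC(=S)SC)c2ccc(OC)c(OC)c2)CO[C@@H]1c1ccc(OC)c(OC)c1
F4 | step 6 | tert-butyl{[(2S,3R,4R)-4-(3,4-dimethoxybenzyl)-2-(3,4-dimethoxyphenyl)oxolan-3-yl]methoxy}dimethylsilane | CC(C)(C)[Si](C)(C)OC[C@H]1[C@@H](Cc2ccc(OC)c(OC)c2)CO[C@@H]1c1ccc(OC)c(OC)c1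
F5 | step 3 | (2S,3S)-2-(3,4-dimethoxyphenyl)-5-oxooxolane-3-carboxylic acid | O=C1C[C@H](C(=O)O)[C@@H](c2ccc(OC)c(OC)c2)O1
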